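**Retrosynthetic overview**
1. Target ⇐ 1(10)-en-2-one (copper hydride sets 10β-H) ⇐ 1(10)-ene diester (allylic oxidation at C2, as valencene → nootkatone).
2. Diester ⇐ 8β-hydroxy-9α,10α-epoxide: Mitsunobu tiglate (inversion at C8), epoxide → allylic alcohol (9α-OH, Δ1(10)), senecioylation.
3. Epoxy alcohol ⇐ (+)-dehydrofukinone: kinetic deconjugation sets C7, Luche reduction, Shi epoxidation.
4. (+)-Dehydrofukinone ⇐ germacrone: proton-initiated transannular C5–C10 closure (germacrane → eudesmane), then 1,2-H and 1,2-Me shifts (eudesmane → eremophilane) in one pot.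
5. Ring order: the ten-membered ring comes with germacrone; both six-membered rings form together in the transannular closure of step 1; no ring is made afterwards.

Assumption: germacrone (achiral bulk isolate of zdravetz/Curcuma oils) is taken as a cheap commercial starting material; eremophilane numbering is used throughout and α/β follow the usual eremophilane drawing (C4- and C5-methyl β).

**Step 1**
Reactants: 1 germacrone [(3E,7E)-3,7-dimethyl-10-(propan-2-ylidene)cyclodeca-3,7-dien-1-one]
Product: 3 (+)-dehydrofukinone [(4S,5R)-eremophila-7(11),9-dien-8-one; 4β,5β-dimethyl], via eudesmadienone 2 (not isolated)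
Conditions: IDPi (5 mol %, enantiomer giving (10R)-2), CHCl3, −40 °C; then TfOH (0.3 equiv), HFIP, 0 °C → rt
Reagents that add atoms: none
Why: Proposed new method: a confined chiral Brønsted acid protonates C1 of one of the two rapidly interconverting helical conformers of achiral 1 while C4=C5 closes transannularly onto C10 (the germacrane → eudesmane closure of the biosynthesis, known for germacrone with achiral acids), fixing the 10β-methyl centre of 2; TfOH in poorly nucleophilic HFIP then reprotonates C4 on the α face (or shifts 5α-H to the C4 cation), the angular methyl migrates suprafacially from C10 to C5, and the C10 cation is discharged irreversibly by loss of H-9 to the conjugated enone, so the cis 4β,5β-dimethyl pattern follows from the anti-periplanar 1,2-shifts; the closest known reaction types are the acid-mediated germacrone → selinadienone cyclisation, enantioselective proton-initiated polyene cyclisations with chiral Brønsted acids, and the acid-triggered eudesmane → eremophilane methyl shift of 4,5-epoxyeudesmanes; which catalyst antipode gives the (10R) series has to be found by experiment.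

**Step 2**
Reactants: 3 (+)-dehydrofukinone
Product: 5 (4S,5R)-7αH-eremophila-9,11-dien-8β-ol (7β-isopropenyl, 8β-OH), via isopropenyl ketone 4 (not isolated)
Conditions: LDA, THF, −78 °C; AcOH, −78 °C; then CeCl3·7H2O, NaBH4, MeOH, −78 → −40 °C
Reagents that add atoms: none
Why: Kinetic deconjugation (3 has no α′-H, so LDA removes a proton from the isopropylidene methyl syn to the carbonyl) followed by α-protonation at C7 on the α face, anti to the angular C5 methyl, gives the 7β-isopropenyl ketone 4, which is trapped at once by Luche 1,2-reduction from the α face (anti to the now pseudoaxial isopropenyl group) to give the 8β-alcohol before C7 can epimerise or reconjugate.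

**Step 3**
Reactants: 5 7αH-eremophila-9,11-dien-8β-ol
Product: 6 9α,10α-epoxy-7αH-eremophil-11-en-8β-ol
Conditions: Shi ketone (D-fructose-derived, 30 mol %), Oxone, K2CO3, Bu4NHSO4, MeCN–DMM–aq. buffer (pH 10.5), 0 °C
Reagents that add atoms: Oxone (potassium peroxymonosulfate), [K+].[O-]S(=O)(=O)OO
Why: Shi dioxirane epoxidation, in which the trisubstituted 9(10)-alkene reacts far faster than the 1,1-disubstituted isopropenyl group and oxygen is delivered to the α face, which is both the catalyst-preferred face for this olefin and the face not shielded by the angular C5 methyl and the C7 isopropenyl group, setting 9α-O and 10α-O.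

**Step 4**
Reactants: 6 9α,10α-epoxy-7αH-eremophil-11-en-8β-ol; 7 tiglic acid [(E)-2-methylbut-2-enoic acid]
Product: 8 9α,10α-epoxy-7αH-eremophil-11-en-8α-yl tiglate
Conditions: PPh3, DIAD, toluene, 0 °C → rt
Reagents that add atoms: tiglic acid (7), C/C=C(\C)C(=O)O
Why: Mitsunobu esterification with SN2 inversion at the now non-allylic C8 carbinol, the carboxylate entering from the open α face, converts the 8β-alcohol into the 8α-tiglate without touching the epoxide or the E geometry of the acid.

**Step 5**
Reactants: 8 9α,10α-epoxy-7αH-eremophil-11-en-8α-yl tiglate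
Product: 10 9α-hydroxy-7αH-eremophila-1(10),11-dien-8α-yl tiglate, via silyl ether 9 (not isolated)
Conditions: TMSOTf, 2,6-lutidine, toluene, −78 °C; DBU, rt; then aq. citric acid, THF
Reagents that add atoms: none
Why: Noyori-type epoxide → allylic silyl ether isomerisation, in which TMSOTf opens the tertiary C10–O bond and base removes a C1 proton (C5 has none), so the C9–O bond keeps its α configuration and the 1(10)-alkene needed for the C2 oxidation is formed.

**Step 6**
Reactants: 10 9α-hydroxy-7αH-eremophila-1(10),11-dien-8α-yl tiglate; 11 senecioyl chloride (3-methylbut-2-enoyl chloride)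
Product: 12 9α-(senecioyloxy)-7αH-eremophila-1(10),11-dien-8α-yl tiglate
Conditions: pyridine, DMAP (cat.), CH2Cl2, 0 °C
Reagents that add atoms: senecioyl chloride (11), CC(C)=CC(=O)Cl
Why: DMAP-catalysed acylation of the only free hydroxyl, with pyridine at 0 °C instead of a trialkylamine so that the senecioyl group does not slip to the β,γ-isomer through the vinylketene; no stereocentre is touched.

**Step 7**
Reactants: 12 9α-(senecioyloxy)-7αH-eremophila-1(10),11-dien-8α-yl tiglate
Product: 13 9α-(senecioyloxy)-8α-(tigloyloxy)-7αH-eremophila-1(10),11-dien-2-one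
Conditions: Rh2(cap)4 (1 mol %), t-BuOOH (5 equiv), NaHCO3, CH2Cl2, rt
Reagents that add atoms: tert-butyl hydroperoxide, CC(C)(C)OO
Why: Dirhodium caprolactamate/TBHP allylic C–H oxidation, in which C2 is the only free allylic ring methylene of the 1(10)-alkene (C9 is blocked by the ester), the same selectivity that converts valencene into nootkatone with the isopropenyl group intact.

**Step 8**
Reactants: 13 9α-(senecioyloxy)-8α-(tigloyloxy)-7αH-eremophila-1(10),11-dien-2-one
Product: 15 8α-(tigloyloxy)-9α-(senecioyloxy)-7αH,10βH-eremophil-11-en-2-one (target), via silyl enol ether 14 (not isolated)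
Conditions: [(Ph3P)CuH]6 (5 mol %), PhMe2SiH, toluene, rt; then 1 M HCl, THF, 0 °C
Reagents that add atoms: none
Why: Stryker-type copper hydride 1,4-reduction, in which hydride goes to C10 on the β face, cis to the angular C5 methyl (as conjugate additions to 4a-methyl-octalones go) and anti to the allylic 9α-acyloxy group, giving the cis-fused 10β-H junction, while the disubstituted enoate esters and the isopropenyl group react much more slowly than the ring enone.

**Compound list**
1 | germacrone, (3E,7E)-3,7-dimethyl-10-(propan-2-ylidene)cyclodeca-3,7-dien-1-one | C/C1=C\CC(=C(C)C)C(=O)C/C(C)=C/CC1 | starting material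
2 | (10R)-eudesma-4,7(11)-dien-8-one (10β-methyl) | CC1=C2CC(=C(C)C)C(=O)C[C@@]2(C)CCC1 | intermediate
3 | (+)-dehydrofukinone, (4S,5R)-eremophila-7(11),9-dien-8-one (4β,5β-dimethyl) | CC(C)=C1C[C@@]2(C)C(CCC[C@@H]2C)=CC1=O | intermediate
4 | 7αH-eremophila-9,11-dien-8-one (4β,5β-dimethyl, 7β-isopropenyl) | C=C(C)[C@H]1C[C@@]2(C)C(CCC[C@@H]2C)=CC1=O | intermediate
5 | 7αH-eremophila-9,11-dien-8β-ol (7β-isopropenyl, 8β-OH) | C=C(C)[C@H]1C[C@@]2(C)C(CCC[C@@H]2C)=C[C@H]1O | intermediate
6 | 9α,10α-epoxy-7αH-eremophil-11-en-8β-ol | C=C(C)[C@H]1C[C@@]2(C)[C@]3(CCC[C@@H]2C)O[C@@H]3[C@H]1O | intermediate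
7 | tiglic acid, (E)-2-methylbut-2-enoic acid | C/C=C(\C)C(=O)O | starting material
8 | 9α,10α-epoxy-7αH-eremophil-11-en-8α-yl tiglate | C=C(C)[C@H]1C[C@@]2(C)[C@]3(CCC[C@@H]2C)O[C@@H]3[C@@H]1OC(=O)/C(C)=C/C | intermediate
9 | 9α-(trimethylsilyloxy)-7αH-eremophila-1(10),11-dien-8α-yl tiglate | C=C(C)[C@H]1C[C@@]2(C)C(=CCC[C@@H]2C)[C@H](O[Si](C)(C)C)[C@@H]1OC(=O)/C(C)=C/C | intermediate
10 | 9α-hydroxy-7αH-eremophila-1(10),11-dien-8α-yl tiglate | C=C(C)[C@H]1C[C@@]2(C)C(=CCC[C@@H]2C)[C@H](O)[C@@H]1OC(=O)/C(C)=C/C | intermediate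
11 | senecioyl chloride, 3-methylbut-2-enoyl chloride | CC(C)=CC(=O)Cl | starting material
12 | 9α-(senecioyloxy)-7αH-eremophila-1(10),11-dien-8α-yl tiglate | C=C(C)[C@H]1C[C@@]2(C)C(=CCC[C@@H]2C)[C@H](OC(=O)C=C(C)C)[C@@H]1OC(=O)/C(C)=C/C | intermediate
13 | 9α-(senecioyloxy)-8α-(tigloyloxy)-7αH-eremophila-1(10),11-dien-2-one | C=C(C)[C@H]1C[C@@]2(C)C(=CC(=O)C[C@@H]2C)[C@H](OC(=O)C=C(C)C)[C@@H]1OC(=O)/C(C)=C/C | intermediate
14 | 2-(dimethylphenylsilyloxy)-9α-(senecioyloxy)-8α-(tigloyloxy)-7αH,10βH-eremophila-1,11-diene | C=C(C)[C@H]1C[C@@]2(C)[C@H](C=C(O[Si](C)(C)c3ccccc3)C[C@@H]2C)[C@H](OC(=O)C=C(C)C)[C@@H]1OC(=O)/C(C)=C/C | intermediate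
15 | 8α-(tigloyloxy)-9α-(senecioyloxy)-7αH,10βH-eremophil-11-en-2-one (CNP0181050.1) | C=C(C)[C@H]1C[C@@]2(C)[C@H](CC(=O)C[C@@H]2C)[C@H](OC(=O)C=C(C)C)[C@@H]1OC(=O)/C(C)=C/C | target

**Totals and risk**
Total step count: 8. Longest linear sequence: 8 steps (1 → 15).

The three steps most likely to fail are steps 1, 2 and 4.

Step 1 may stop at the eudesmane stage, because the acid-only 1,2-H/1,2-Me shift is not established chemistry. The fallback sets out from 2, isolated after the chiral-acid stage, and uses the epoxide-triggered methyl shift that is known for eudesmanes. mCPBA (NaHCO3, CH2Cl2, 0 °C) epoxidises the tetrasubstituted 4(5)-alkene on the α face, anti to the 10β-methyl, to give 4α,5α-epoxyeudesm-7(11)-en-8-one F1. BF3·OEt2 (toluene, −78 °C) opens the epoxide at C5, the C10 methyl migrates anti to the departing oxygen and H-9 is lost, giving 4α-hydroxyeremophila-7(11),9-dien-8-one F2. Methyl chlorooxoacetate with DMAP gives the tertiary methyl oxalate F3. Bu3SnH/AIBN (toluene, 100 °C) removes the oxygen, the C4 radical taking hydrogen anti to the C5 methyl, and the route is rejoined at 3.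

Step 2 may give the wrong C7 epimer or reconjugate, since the 7β-isopropenyl ketone is the less stable epimer and is set only by a kinetic protonation. The fallback sets out from 3 and delivers the C7 hydrogen from palladium instead of from a proton source. SeO2/t-BuOOH hydroxylates the isopropylidene methyl to (E)-12-hydroxyeremophila-7(11),9-dien-8-one F4, and methyl chloroformate with pyridine gives the methyl carbonate F5. Tsuji hydrogenolysis (Pd2(dba)3, PBu3, HCO2H–Et3N, THF) ionises the carbonate with palladium on the less hindered α face and transfers hydride to C7, the more substituted allyl terminus. This gives the deconjugated ketone 4, where the route is rejoined, and the Luche reduction of step 2 then leads to 5.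

Step 4 may be too slow, because tiglic acid is a weak Mitsunobu acid and the C8 carbinol is hindered. The fallback sets out from 6 and separates inversion from tigloylation. Mitsunobu reaction with 4-nitrobenzoic acid (PPh3, DIAD) gives 9α,10α-epoxy-7αH-eremophil-11-en-8α-yl 4-nitrobenzoate F6. K2CO3/MeOH frees 9α,10α-epoxy-7αH-eremophil-11-en-8α-ol F7. Yamaguchi esterification with tiglic acid 7 (2,4,6-trichlorobenzoyl chloride, Et3N, DMAP) then gives 8, where the route is rejoined.

**Further compounds**
F1 | step 1 | 4α,5α-epoxyeudesm-7(11)-en-8-one | C[C@@]12CCC[C@]3(C)CC(=O)C(=C(C)C)C[C@@]13O2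
F2 | step 1 | 4α-hydroxyeremophila-7(11),9-dien-8-one | CC(C)=C1C[C@@]2(C)C(CCC[C@@]2(C)O)=CC1=O
F3 | step 1 | methyl oxalate of 4α-hydroxyeremophila-7(11),9-dien-8-one | CC(C)=C1C[C@@]2(C)C(CCC[C@@]2(C)OC(=O)C(=O)OC)=CC1=O
F4 | step 2 | (E)-12-hydroxyeremophila-7(11),9-dien-8-one | OC/C(C)=C1\C[C@@]2(C)C(CCC[C@@H]2C)=CC1=O
F5 | step 2 | methyl carbonate of (E)-12-hydroxyeremophila-7(11),9-dien-8-one | COC(=O)OC/C(C)=C1\C[C@@]2(C)C(CCC[C@@H]2C)=CC1=O
F6 | step 4 | 9α,10α-epoxy-7αH-eremophil-11-en-8α-yl 4-nitrobenzoate | C=C(C)[C@H]1C[C@@]2(C)[C@]3(CCC[C@@H]2C)O[C@@H]3[C@@H]1OC(=O)c4ccc(cc4)[N+](=O)[O-]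
F7 | step 4 | 9α,10α-epoxy-7αH-eremophil-11-en-8α-ol | C=C(C)[C@H]1C[C@@]2(C)[C@]3(CCC[C@@H]2C)O[C@@H]3[C@@H]1O
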